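The γ-lactone ring is opened at two bonds: ring oxygen–C8 (the ten-membered-ring carbon that carries it) and C11–C12 (α-carbon–carbonyl). That leaves CO2, an alkenyl anion at C11 and an electrophilic C8. Since the neighbouring ring carbon C9 carries the ester oxygen, C8/C9 is read as a trans-epoxide opened with inversion at C8. The key step does this in one pot on an acyclic (Z)-2-bromoallylic alcohol bearing that epoxide: Br–Li exchange, CO2 capture, 5-exo closure to a butenolide. Its bromomethyl derivative then serves as allyl donor in a CrCl2-mediated closure of the ten-membered ring at C6–C7, which also unveils the exocyclic methylene.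

Key step: step 10

Remark on labels: germacrane atom labels are used for all compounds. C1=C10 is the ring alkene (C10 bears methyl C14), C4/C5 the ring epoxide (C4 bears methyl C15), C6 the carbinol carbon, C7 the ring carbon bearing C11, C8 the ring carbon bearing the lactone oxygen, C9 the ring carbon bearing the isobutyrate; C11, C12 and C13 are the lactone α-carbon, the carbonyl carbon and the exocyclic methylene.

Step 1
Reactants: 1 geraniol
Product: 2 (2S,3S)-2,3-epoxygeraniol
Conditions: Ti(OiPr)4 (cat.), L-(+)-diethyl tartrate (cat.), tBuOOH, 4 Å MS, CH2Cl2, −20 °C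
Reagents that add atoms: tert-butyl hydroperoxide CC(C)(C)OO
Why: Katsuki–Sharpless asymmetric epoxidation: only the titanium-bound allylic alcohol is epoxidised (the C1=C10 alkene is left), and the L-(+)-tartrate ligand directs oxygen to the alkene face that gives the (2S,3S)-epoxy alcohol, which sets C4 and C5 (4S,5S).

Step 2
Reactants: 2 (2S,3S)-2,3-epoxygeraniol
Product: 3 4-methoxybenzyl (PMB) ether of 2
Conditions: NaH, PMBCl, Bu4NI (cat.), THF–DMF, 0 → 23 °C
Reagents that add atoms: 4-methoxybenzyl chloride COc1ccc(CCl)cc1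
Why: Williamson etherification of the sodium alkoxide, which in THF–DMF at 0 °C is alkylated faster than it undergoes Payne rearrangement; the PMB ether masks the C6 oxygen through the organometallic steps and can later be removed oxidatively beside an allylic bromide.

Step 3
Reactants: 3 PMB ether of 2
Product: 4 C9 allylic alcohol (E)
Conditions: SeO2 (cat.), tBuOOH, CH2Cl2, 0 → 23 °C
Reagents that add atoms: tert-butyl hydroperoxide CC(C)(C)OO
Why: SeO2-catalysed allylic oxidation (ene reaction, then [2,3]-sigmatropic shift) is selective for the (E)-methyl group of the terminal trisubstituted alkene and should give the (E)-allylic alcohol with oxygen on C9; enal 6 formed by over-oxidation is not a loss because step 4 converges both.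

Step 4
Reactants: 4 C9 allylic alcohol, 5 ethyl (triphenylphosphoranylidene)acetate
Product: 7 ethyl (2E,4E)-dienoate (C7 ester), via enal 6 (not isolated)
Conditions: MnO2 (excess), 5, CH2Cl2, 23 °C
Reagents that add atoms: none
Why: Tandem oxidation–Wittig olefination: MnO2 oxidises only the allylic alcohol and the stabilised ylide traps enal 6 as it forms, giving the new C8=C9 double bond with (E) geometry as expected for a stabilised ylide.

Step 5
Reactants: 7 ethyl (2E,4E)-dienoate
Product: 8 (2E,4E)-dienol (C7 alcohol)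
Conditions: iBu2AlH, CH2Cl2, −78 °C; aq. sodium potassium tartrate
Reagents that add atoms: none
Why: 1,2-Reduction of the conjugated ester by iBu2AlH at −78 °C gives the dienol needed for hydroxyl-directed epoxidation and leaves the epoxide and the PMB ether untouched.

Step 6
Reactants: 8 (2E,4E)-dienol
Product: 9 bis-epoxy alcohol (4S,5S,8S,9S)
Conditions: Ti(OiPr)4 (cat.), L-(+)-diethyl tartrate (cat.), tBuOOH, 4 Å MS, CH2Cl2, −25 °C
Reagents that add atoms: tert-butyl hydroperoxide CC(C)(C)OO
Why: Second Katsuki–Sharpless epoxidation: of the two alkenes of the 2,4-dienol only the one allylic to the hydroxyl (C8=C9) is epoxidised, and the L-(+)-tartrate catalyst again gives the (2S,3S)-epoxy alcohol by reagent control, which sets C8 and C9 (8S,9S) independently of the remote epoxide.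

Step 7
Reactants: 5 ethyl (triphenylphosphoranylidene)acetate
Product: 11 ethyl bromo(triphenylphosphoranylidene)acetate, via bromophosphonium bromide 10 (not isolated)
Conditions: Br2, CH2Cl2, −78 → 0 °C; then Et3N
Reagents that add atoms: bromine BrBr
Why: Electrophilic bromination of the stabilised ylide at carbon gives phosphonium salt 10, whose remaining acidic C–H is removed by Et3N to give the bromo ylide (known ylide halogenation).

Step 8
Reactants: 9 bis-epoxy alcohol, 11 ethyl bromo(triphenylphosphoranylidene)acetate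
Product: 13 ethyl (Z)-2-bromo enoate, via epoxy aldehyde 12 (not isolated)
Conditions: Dess–Martin periodinane, NaHCO3, CH2Cl2, 0 °C; then 11, 0 → 23 °C
Reagents that add atoms: none
Why: One-pot Dess–Martin oxidation/Wittig olefination avoids isolation of the labile α,β-epoxy aldehyde 12, and the stabilised bromo ylide should place the ester trans to C8, i.e. bromine cis to C8 ((Z)-2-bromo enoate), which is the geometry the later carboxylate needs.

Step 9
Reactants: 13 ethyl (Z)-2-bromo enoate
Product: 14 (Z)-2-bromoallylic alcohol (C13 alcohol, C11 bromide)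
Conditions: iBu2AlH, CH2Cl2, −78 °C; aq. sodium potassium tartrate
Reagents that add atoms: none
Why: 1,2-Reduction of the ester by iBu2AlH at −78 °C gives the 2-bromoallylic alcohol, whose free hydroxyl is wanted for the next step; the alkenyl bromide and both epoxides are not attacked at this temperature.

Step 10
Reactants: 14 (Z)-2-bromoallylic alcohol
Product: 17 (5R)-3-(hydroxymethyl)butenolide with free (9S)-hydroxyl, via dilithio alkenyl alkoxide 15 (not isolated), via dilithium carboxylate carbonate 16 (not isolated)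
Conditions: tBuLi (3.1 equiv), THF, −78 °C; CO2 (1 atm), −78 → 40 °C; AcOH, 0 °C
Reagents that add atoms: carbon dioxide O=C=O
Why: tBuLi first forms the lithium alkoxide (which cannot β-eliminate, as known for the dilithio derivative of 2-bromoallyl alcohol) and then exchanges bromine for lithium with retention of the (Z) geometry, and alkenyllithium 15 adds to CO2 to form C11–C12. The carboxylate of 16 sits cis to C8 on the trisubstituted alkene and opens the 8S,9S epoxide at C8 by intramolecular SN2 attack, forming the O–C8 bond; the closest known reaction types are carboxylation of 2-lithioallyl alkoxides and lactonisation of (Z)-γ,δ-epoxy-α,β-unsaturated acids to 5-(1-hydroxyalkyl)butenolides. The butenolide ring closes in the 5-exo-tet mode. C8 is set by stereospecific inversion of the Sharpless epoxide carbon (8S to 8R) and C9 keeps its configuration (9S) as the epoxide oxygen becomes the C9 hydroxyl, so the erythro O–C8/O–C9 pair of the target results. The step needs attack at C8 and not at the equally allylic C9 (6-endo) or by the C13 oxygen: the cis carboxylate favours the five-membered exo closure under non-acidic conditions that give C9 no cationic character, the C13 oxygen is trans to C8 and cannot reach it, and the CO2 atmosphere keeps the liberated alkoxides as non-basic carbonates so that the acidic C8–H of the butenolide is not removed before the acetic acid quench.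

Step 11
Reactants: 17 3-(hydroxymethyl)butenolide diol
Product: 18 3-(bromomethyl)butenolide with free C9 hydroxyl
Conditions: CBr4, PPh3, CH2Cl2, −30 → 0 °C
Reagents that add atoms: carbon tetrabromide BrC(Br)(Br)Br
Why: Appel reaction: the primary allylic hydroxyl is converted to the bromide by SN2 displacement of its oxyphosphonium salt much faster than the hindered secondary C9 hydroxyl reacts at −30 °C.

Step 12
Reactants: 18 3-(bromomethyl)butenolide
Product: 19 C9 isobutyrate
Conditions: iPrCOCl, 2,4,6-collidine, CH2Cl2, 0 → 23 °C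
Reagents that add atoms: isobutyryl chloride CC(C)C(=O)Cl
Why: Acylation of the secondary alcohol by the acid chloride, for which the hindered and poorly nucleophilic base collidine only removes HCl and should not displace the reactive allylic bromide; the C9 configuration is untouched.

Step 13
Reactants: 19 C9 isobutyrate (PMB ether)
Product: 20 2,3-epoxy alcohol (free C6 hydroxyl)
Conditions: DDQ, CH2Cl2–pH 7 buffer (NaH2PO4/Na2HPO4), 0 → 23 °C
Reagents that add atoms: none
Why: Oxidative cleavage of the PMB ether by DDQ (hydride abstraction from the electron-rich benzylic position, hydrolysis of the oxocarbenium ion) proceeds near neutrality and should spare the epoxide, the allylic bromide, the ester and the butenolide.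

Step 14
Reactants: 20 2,3-epoxy alcohol
Product: 21 α,β-epoxy aldehyde (C6 aldehyde)
Conditions: Dess–Martin periodinane, NaHCO3, CH2Cl2, 0 °C
Reagents that add atoms: none
Why: Buffered Dess–Martin oxidation of the 2,3-epoxy alcohol to the α,β-epoxy aldehyde, which has no enolisable stereocentre and is used at once.

Step 15
Reactants: 21 α,β-epoxy aldehyde
Product: 23 target germacranolide CNP0220196.1, via allylchromium dichloride 22 (not isolated)
Conditions: CrCl2 (excess), THF, 23 °C, slow addition of 21 (high dilution); aq. NH4Cl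
Reagents that add atoms: none
Why: Nozaki–Hiyama-type allylation run as a ring closure: divalent chromium reduces the allylic bromide to allylchromium species 22, which adds through its γ-carbon C7 to the C6 aldehyde in a chair transition state, so that the C6–C7 bond forms anti to the C9 substituent on C8 (trans-fused lactone, 7S), the ring-locked (E)-type allyl unit gives the anti C6/C7 relationship and Felkin–Anh attack anti to the epoxide C5–O bond gives 6S, all three elements pointing to the same diastereomer, while the allylic transposition creates the exocyclic methylene.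

Compound list
1 | geraniol, (2E)-3,7-dimethylocta-2,6-dien-1-ol | OC/C=C(\C)CCC=C(C)C | starting material
2 | (2S,3S)-2,3-epoxygeraniol, [(2S,3S)-3-methyl-3-(4-methylpent-3-en-1-yl)oxiran-2-yl]methanol | OC[C@@H]1O[C@@]1(C)CCC=C(C)C | intermediate
3 | (2S,3S)-2-{[(4-methoxybenzyl)oxy]methyl}-3-methyl-3-(4-methylpent-3-en-1-yl)oxirane | COc1ccc(COC[C@@H]2O[C@@]2(C)CCC=C(C)C)cc1 | intermediate
4 | (2E)-5-[(2S,3S)-3-{[(4-methoxybenzyl)oxy]methyl}-2-methyloxiran-2-yl]-2-methylpent-2-en-1-ol | COc1ccc(COC[C@@H]2O[C@@]2(C)CC/C=C(\C)CO)cc1 | intermediate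
5 | ethyl (triphenylphosphoranylidene)acetate | CCOC(=O)C=P(c1ccccc1)(c1ccccc1)c1ccccc1 | starting material
6 | (2E)-5-[(2S,3S)-3-{[(4-methoxybenzyl)oxy]methyl}-2-methyloxiran-2-yl]-2-methylpent-2-enal | COc1ccc(COC[C@@H]2O[C@@]2(C)CC/C=C(\C)C=O)cc1 | intermediate (not isolated)
7 | ethyl (2E,4E)-7-[(2S,3S)-3-{[(4-methoxybenzyl)oxy]methyl}-2-methyloxiran-2-yl]-4-methylhepta-2,4-dienoate | COc1ccc(COC[C@@H]2O[C@@]2(C)CC/C=C(C)/C=C/C(=O)OCC)cc1 | intermediate
8 | (2E,4E)-7-[(2S,3S)-3-{[(4-methoxybenzyl)oxy]methyl}-2-methyloxiran-2-yl]-4-methylhepta-2,4-dien-1-ol | COc1ccc(COC[C@@H]2O[C@@]2(C)CC/C=C(C)/C=C/CO)cc1 | intermediate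
9 | {(2S,3S)-3-[(2E)-5-((2S,3S)-3-{[(4-methoxybenzyl)oxy]methyl}-2-methyloxiran-2-yl)pent-2-en-2-yl]oxiran-2-yl}methanol (4S,5S,8S,9S) | COc1ccc(COC[C@@H]2O[C@@]2(C)CC/C=C(\C)[C@@H]3O[C@H]3CO)cc1 | intermediate
10 | (1-bromo-2-ethoxy-2-oxoethyl)triphenylphosphonium bromide | CCOC(=O)C(Br)[P+](c1ccccc1)(c1ccccc1)c1ccccc1.[Br-] | intermediate (not isolated)
11 | ethyl bromo(triphenylphosphoranylidene)acetate | CCOC(=O)C(Br)=P(c1ccccc1)(c1ccccc1)c1ccccc1 | intermediate
12 | (2R,3S)-3-[(2E)-5-((2S,3S)-3-{[(4-methoxybenzyl)oxy]methyl}-2-methyloxiran-2-yl)pent-2-en-2-yl]oxirane-2-carbaldehyde | COc1ccc(COC[C@@H]2O[C@@]2(C)CC/C=C(\C)[C@@H]3O[C@H]3C=O)cc1 | intermediate (not isolated)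
13 | ethyl (2Z)-2-bromo-3-{(2S,3S)-3-[(2E)-5-((2S,3S)-3-{[(4-methoxybenzyl)oxy]methyl}-2-methyloxiran-2-yl)pent-2-en-2-yl]oxiran-2-yl}prop-2-enoate | COc1ccc(COC[C@@H]2O[C@@]2(C)CC/C=C(\C)[C@@H]3O[C@H]3/C=C(\Br)C(=O)OCC)cc1 | intermediate
14 | (2Z)-2-bromo-3-{(2S,3S)-3-[(2E)-5-((2S,3S)-3-{[(4-methoxybenzyl)oxy]methyl}-2-methyloxiran-2-yl)pent-2-en-2-yl]oxiran-2-yl}prop-2-en-1-ol | COc1ccc(COC[C@@H]2O[C@@]2(C)CC/C=C(\C)[C@@H]3O[C@H]3/C=C(\Br)CO)cc1 | intermediate
15 | dilithio derivative of 14 (lithium on C11, lithium alkoxide on the C13 oxygen) | COc1ccc(COC[C@@H]2O[C@@]2(C)CC/C=C(\C)[C@@H]3O[C@H]3/C=C(\[Li])CO[Li])cc1 | intermediate (not isolated)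
16 | dilithium salt of the (Z)-C11 carboxylic acid whose C13 oxygen is carbonated (epoxide still closed) | COc1ccc(COC[C@@H]2O[C@@]2(C)CC/C=C(\C)[C@@H]3O[C@H]3/C=C(\C(=O)O[Li])COC(=O)O[Li])cc1 | intermediate (not isolated)
17 | (5R)-5-{(1S,2E)-1-hydroxy-5-[(2S,3S)-3-{[(4-methoxybenzyl)oxy]methyl}-2-methyloxiran-2-yl]-2-methylpent-2-en-1-yl}-3-(hydroxymethyl)furan-2(5H)-one | COc1ccc(COC[C@@H]2O[C@@]2(C)CC/C=C(\C)[C@H](O)[C@@H]3OC(=O)C(CO)=C3)cc1 | intermediate
18 | (5R)-3-(bromomethyl)-5-{(1S,2E)-1-hydroxy-5-[(2S,3S)-3-{[(4-methoxybenzyl)oxy]methyl}-2-methyloxiran-2-yl]-2-methylpent-2-en-1-yl}furan-2(5H)-one | COc1ccc(COC[C@@H]2O[C@@]2(C)CC/C=C(\C)[C@H](O)[C@@H]3OC(=O)C(CBr)=C3)cc1 | intermediate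
19 | (1S,2E)-1-[(2R)-4-(bromomethyl)-5-oxo-2,5-dihydrofuran-2-yl]-5-[(2S,3S)-3-{[(4-methoxybenzyl)oxy]methyl}-2-methyloxiran-2-yl]-2-methylpent-2-en-1-yl 2-methylpropanoate | COc1ccc(COC[C@@H]2O[C@@]2(C)CC/C=C(\C)[C@H](OC(=O)C(C)C)[C@@H]3OC(=O)C(CBr)=C3)cc1 | intermediate
20 | (1S,2E)-1-[(2R)-4-(bromomethyl)-5-oxo-2,5-dihydrofuran-2-yl]-5-[(2S,3S)-3-(hydroxymethyl)-2-methyloxiran-2-yl]-2-methylpent-2-en-1-yl 2-methylpropanoate | OC[C@@H]1O[C@@]1(C)CC/C=C(\C)[C@H](OC(=O)C(C)C)[C@@H]2OC(=O)C(CBr)=C2 | intermediate
21 | (1S,2E)-1-[(2R)-4-(bromomethyl)-5-oxo-2,5-dihydrofuran-2-yl]-5-[(2S,3R)-3-formyl-2-methyloxiran-2-yl]-2-methylpent-2-en-1-yl 2-methylpropanoate | O=C[C@@H]1O[C@@]1(C)CC/C=C(\C)[C@H](OC(=O)C(C)C)[C@@H]2OC(=O)C(CBr)=C2 | intermediate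
22 | allylchromium dichloride derived from 21 (CrCl2 group on C13 in place of bromine) | O=C[C@@H]1O[C@@]1(C)CC/C=C(\C)[C@H](OC(=O)C(C)C)[C@@H]2OC(=O)C(C[Cr](Cl)Cl)=C2 | intermediate (not isolated)
23 | CNP0220196.1, (1(10)E,4S,5S,6S,7S,8R,9S)-4,5-epoxy-6-hydroxy-9-(2-methylpropanoyloxy)germacra-1(10),11(13)-dien-12,8-olide | C=C1C(=O)O[C@@H]2[C@@H]1[C@H](O)[C@@H]1O[C@@]1(C)CC/C=C(\C)[C@@H]2OC(=O)C(C)C | target

Total step count: 15
Longest linear sequence: 14 steps (steps 1–6 and 8–15, from geraniol)

Steps most likely to fail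

1. Step 15. The ring closure may show poor facial selectivity at the aldehyde carbon C6 (the Felkin–Anh and chair demands need not both be met in a strained ten-membered transition state), beside competing intermolecular coupling. The fallback sets out from 21 and comes back at 23. The ring is closed as in step 15 and the C6 epimer of the target F1 formed beside 23 is not separated. The carbinol mixture is oxidised (Dess–Martin periodinane, NaHCO3, CH2Cl2, 0 °C) to the C6 ketone F2. F2 is then reduced under reagent control (Corey–Bakshi–Shibata reduction, the 2-methyl-oxazaborolidine enantiomer that delivers hydride to the face giving 6S, catecholborane, toluene, −78 °C) to 23. C6 is then set by ketone reduction and no longer by the C–C bond formation.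

2. Step 10. The organolithium may attack the vinyl epoxide, or the carboxylate may open the epoxide at C9 if ring closure is still incomplete when the mixture is acidified. The fallback sets out from 9 and comes back at 17. 9 is oxidised to 12 as in step 8 and olefinated with ethyl 2-[bis(2,2,2-trifluoroethoxy)phosphoryl]-2-bromoacetate, a known (E)-selective Horner–Wadsworth–Emmons reagent (KOtBu, 18-crown-6, THF, −78 °C), to the (E)-2-bromo enoate F3, in which the ester is cis to C8. Saponification (LiOH, THF–H2O, 0 °C, then pH 5 buffer) should close the carboxylate onto C8 with inversion to the α-bromobutenolide F4. Stille coupling of F4 with (tributylstannyl)methanol (Pd(PPh3)4, dioxane, 80 °C) installs C13 and gives 17. No organolithium is used and the carbonyl carbon comes from the phosphonate.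

3. Step 12. The reactive allylic bromide may be displaced, or may alkylate the base, during acylation. The fallback sets out from 17 and comes back at 19. The primary hydroxyl is silylated selectively (TBSCl, imidazole, CH2Cl2, −20 °C) to the silyl ether F5. The C9 hydroxyl is esterified under nucleophilic catalysis (isobutyric anhydride, DMAP, Et3N, CH2Cl2) to the silyl ether isobutyrate F6. The silyl group is removed (HF·pyridine, pyridine, THF, 0 °C) to the hydroxymethyl butenolide isobutyrate F7, and Appel bromination as in step 11 gives 19. The ester is thus in place before any allylic bromide is present.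

Further compounds
F1 | step 15 | C6 epimer of 23, (1(10)E,4S,5S,6R,7S,8R,9S)-4,5-epoxy-6-hydroxy-9-(2-methylpropanoyloxy)germacra-1(10),11(13)-dien-12,8-olide | C=C1C(=O)O[C@@H]2[C@@H]1[C@@H](O)[C@@H]1O[C@@]1(C)CC/C=C(\C)[C@@H]2OC(=O)C(C)C
F2 | step 15 | C6 ketone, (1(10)E,4S,5R,7R,8R,9S)-4,5-epoxy-6-oxo-9-(2-methylpropanoyloxy)germacra-1(10),11(13)-dien-12,8-olide | C=C1C(=O)O[C@@H]2[C@@H]1C(=O)[C@@H]1O[C@@]1(C)CC/C=C(\C)[C@@H]2OC(=O)C(C)C
F3 | step 10 | ethyl (2E)-2-bromo-3-{(2S,3S)-3-[(2E)-5-((2S,3S)-3-{[(4-methoxybenzyl)oxy]methyl}-2-methyloxiran-2-yl)pent-2-en-2-yl]oxiran-2-yl}prop-2-enoate | COc1ccc(COC[C@@H]2O[C@@]2(C)CC/C=C(\C)[C@@H]3O[C@H]3/C=C(/Br)C(=O)OCC)cc1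
F4 | step 10 | (5R)-3-bromo-5-{(1S,2E)-1-hydroxy-5-[(2S,3S)-3-{[(4-methoxybenzyl)oxy]methyl}-2-methyloxiran-2-yl]-2-methylpent-2-en-1-yl}furan-2(5H)-one | COc1ccc(COC[C@@H]2O[C@@]2(C)CC/C=C(\C)[C@H](O)[C@@H]3OC(=O)C(Br)=C3)cc1
F5 | step 12 | tert-butyldimethylsilyl ether of 17 at the C13 oxygen | COc1ccc(COC[C@@H]2O[C@@]2(C)CC/C=C(\C)[C@H](O)[C@@H]3OC(=O)C(CO[Si](C)(C)C(C)(C)C)=C3)cc1
F6 | step 12 | C9 isobutyrate of F5 | COc1ccc(COC[C@@H]2O[C@@]2(C)CC/C=C(\C)[C@H](OC(=O)C(C)C)[C@@H]3OC(=O)C(CO[Si](C)(C)C(C)(C)C)=C3)cc1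
F7 | step 12 | C9 isobutyrate of 17 with free C13 hydroxyl | COc1ccc(COC[C@@H]2O[C@@]2(C)CC/C=C(\C)[C@H](OC(=O)C(C)C)[C@@H]3OC(=O)C(CO)=C3)cc1
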